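The numbers in the tables were computed for substances that don't exist.

Answer two questions for this flask, in order.

| flask | substrate | remark | time |
|---|---|---|---|
| elm | 0.045 M | run made earlier |  |
| alder | 0.18 M | run made earlier |  |
| flask | 0.090 M |  | 3.0 d |

| run | time / d | isomer of the product / % | target / % |
|---|---|---|---|
| elm | 0.208 | 11.0 | 16.7 |
| elm | 0.417 | 19.9 | 24.5 |
| elm | 1.04 | 32.5 | 32.1 |
| elm | 2.50 | 38.4 | 32.9 |
| alder | 0.333 | 14.4 | 21.2 |
| alder | 0.833 | 21.7 | 34.0 |
| alder | 1.67 | 22.8 | 43.5 |
| alder | 2.50 | 19.7 | 47.9 |

(readings scatter by 0.3 percentage points)

1. ratio of isomer of the product to target at 10 min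
2. ratio of isomer of the product to target at 3.0 d
3. which of isomer of the product and target there is more of at 3.0 d

- percentages count the substrate that a species holds: one self-condensation product counts as two
- target is meant together with its crystals
- solid, in amounts per volume of the solution: crystals
- candidate steps: substrate <-> isomer of the product; target <-> isomer of the product; substrate <-> target; crystals <-> target; 2 substrate -> self-condensation product

Take isomer of the product and target as fractions of the charge, and call isomer over target the ratio.

First, does the charge matter at the start? The first readings, at 0.208 d in elm and 0.333 d in alder, give a ratio of 0.659 and 0.679, although alder holds 4.00 times the charge of elm. So treat the start as kinetic control, with a ratio that ignores the charge. Elm's ratio climbs after that reading, so set the flask's ratio at 10 min under 0.659.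

Second, what does the charge do late? Both runs have a reading at 2.50 d: the ratio is 1.17 in elm and 0.411 in alder. Alder lies two doublings above elm, so take the square root of their quotient. That gives 0.594, the doubling factor: what one doubling of the charge multiplies the late ratio by. The flask lies one doubling above elm, so reckon its late ratio at 0.693, less than one, and expect target to lead. Elm's ratio is still rising and alder's still falling at that reading, so treat this as a rough figure for 3.0 d.

The forecast gives 0.45 at 10 min; it differs from this reckoning late, with 1.02 at 3.0 d and isomer of the product ahead, on the words “isomer is slightly favoured”.

The flask gives 0.580 at 10 min and 0.547 at 3.0 d, with target ahead, 47.4 % against 25.9 %.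

    substrate ⇌ isomer of the product (K = 2.13, k = 0.0267 h⁻¹)
    target ⇌ isomer of the product (k = 0.0220 h⁻¹)
    substrate ⇌ target (K = 1.10, k = 0.0463 h⁻¹)
    crystals ⇌ target, rate k4*(cs4 - [target]) while solid is left; crystals form when [target] > cs4 (solubility = 9.60 mM, k = 0.281 h⁻¹)
    2 substrate → self-condensation product (k = 0.117 L mol⁻¹ h⁻¹)

The doubling factor put this flask at 0.693, on the correct side of one, though the flask's ratio is 0.547. In this flask crystals hold 36.4 % of the charge at 3.0 d; take away the step from target into crystals and the ratio goes from 0.547 to 1.87, which turns the lead. Apply the factor once more, one doubling above alder: it gives 0.244 for the flask charged with 0.36 M, and that flask stands at 0.282 at 3.0 d.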